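**Retrosynthetic overview**
- The target is the mono-methyl ester of a meso cyclobutane-1,2-dicarboxylic acid, so the last step is an enantioselective methanolysis of the meso cyclic anhydride; this C–O bond formation sets the absolute configuration of all four stereocentres at once.
- The meso anhydride (cyclobutane and fused anhydride ring together, all relative stereochemistry) comes from an intramolecular head-to-head [2+2] photocycloaddition of the acyclic symmetric anhydride of (E)-3-(pyranonyl)but-2-enoic acid.
- The enoic acid comes from its ethyl ester, whose 2-pyranone ring is made by dehydrogenating a 5,6-dihydropyranone.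
- The dihydropyranone comes from a vinylogous aldol–lactonisation of the dienolate of ethyl 3-methoxy-2-methylbut-2-enoate with ethyl (E)-3-methyl-4-oxobut-2-enoate.
- Ring order: the two pyranones first (on the monomer), then cyclobutane plus anhydride in one step, then anhydride opening.

Pyr = 4-methoxy-3-methyl-2-oxo-2H-pyran-6-yl.

Assumption: quinidine is taken to attack the same enantiotopic carbonyl of 11 as it does in simple cis-fused bicyclic meso anhydrides (recalled, not verified, sense of induction); the configuration of 12 is checked by X-ray or rotation after step 6, and if it were opposite, quinine would replace quinidine with nothing else changed.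

**Step 1**
Reactants: 1 ethyl 2-methyl-3-oxobutanoate (racemic)
Product: 2 ethyl (E)-3-methoxy-2-methylbut-2-enoate
Conditions: HC(OMe)3 (1.5 equiv), conc. H2SO4 (cat.), neat, rt, 24 h; distil
Reagents that add atoms: trimethyl orthoformate, COC(OC)OC
Why: Acid-catalysed ketalisation and loss of methanol (orthoester enol-ether formation) gives the conjugated β-methoxy enoate, mainly E; the geometry is erased anyway in the dienolate of step 2.

**Step 2**
Reactants: 2 ethyl (E)-3-methoxy-2-methylbut-2-enoate; 3 ethyl (E)-3-methyl-4-oxobut-2-enoate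
Product: 6 ethyl (E)-3-(4-methoxy-5-methyl-6-oxo-3,6-dihydro-2H-pyran-2-yl)but-2-enoate (racemic), via lithium dienolate 4 (not isolated), via lithium aldolate 5 (not isolated)
Conditions: LDA (1.1 equiv), THF, −78 °C, 45 min; 3, −78 °C → rt; aq. NH4Cl
Reagents that add atoms: none
Why: Vinylogous (γ-selective) aldol addition of the dienolate to the aldehyde, then lactonisation of the δ-alkoxide onto the cis ethyl ester (kavalactone-type aldol–lactonisation); α-attack is blocked by the 2-methyl group, the new C6 centre is racemic and is removed in step 3, and the E-enoate of 3 is untouched.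

**Step 3**
Reactants: 6 ethyl (E)-3-(4-methoxy-5-methyl-6-oxo-3,6-dihydro-2H-pyran-2-yl)but-2-enoate
Product: 7 ethyl (E)-3-(4-methoxy-3-methyl-2-oxo-2H-pyran-6-yl)but-2-enoate
Conditions: DDQ (1.5 equiv), 1,4-dioxane, 100 °C
Reagents that add atoms: none
Why: DDQ dehydrogenation of a 5,6-dihydro-4-methoxy-2-pyranone to the 2-pyranone (as in kavain to dehydrokavain), driven by hydride loss from the allylic, O-bearing C6–H and formation of the aromatic pyranone; the ester and E-alkene are inert to DDQ.

**Step 4**
Reactants: 7 ethyl (E)-3-(4-methoxy-3-methyl-2-oxo-2H-pyran-6-yl)but-2-enoate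
Product: 9 (E)-3-(4-methoxy-3-methyl-2-oxo-2H-pyran-6-yl)but-2-enoic acid, via trimethylstannyl ester 8 (not isolated)
Conditions: Me3SnOH (5 equiv), 1,2-dichloroethane, 80 °C; 1 M HCl wash
Reagents that add atoms: trimethyltin hydroxide, C[Sn](C)(C)O
Why: Me3SnOH ester hydrolysis cleaves the unhindered ethyl ester under near-neutral conditions that should leave the 4-methoxy-2-pyranone (at risk of ring opening with aqueous hydroxide) intact; no stereocentre is involved and the E geometry is kept.

**Step 5**
Reactants: 9 (E)-3-(4-methoxy-3-methyl-2-oxo-2H-pyran-6-yl)but-2-enoic acid (2 equiv)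
Product: 11 (1R,5S,6R,7S)-6,7-bis(4-methoxy-3-methyl-2-oxo-2H-pyran-6-yl)-6,7-dimethyl-3-oxabicyclo[3.2.0]heptane-2,4-dione (meso; both Pyr cis to the ring-fusion H atoms and both methyls cis to the anhydride carbonyl carbons), via symmetric acyclic anhydride 10 (not isolated)
Conditions: DCC (0.5 equiv per acid), dry CH2Cl2, 0 °C → rt, filter; filtrate diluted to 0.01 M, [Ir(dF(CF3)ppy)2(dtbbpy)]PF6 (1 mol%), degassed, 450 nm LEDs, rt; crystallise (no aqueous work-up)
Reagents that add atoms: none
Why: Proposed new method: the acyclic carboxylic anhydride serves as its own tether for a sensitised intramolecular enoate–enoate [2+2] — triplet energy transfer from the Ir sensitiser (61 kcal/mol) to one pyranonyl-enoate arm (estimated 50–55 kcal/mol, no direct absorption at 450 nm, so the pyranone is not photolysed), then 5-exo α–α′ bonding (rule of five for 1,6-dienes) gives the succinic-anhydride ring and a bis-tertiary, pyranone-stabilised 1,4-diradical that closes to the cyclobutane with its two adjacent quaternary carbons; the five-membered anhydride enforces head-to-head connectivity and cis carbonyl carbons, and closure should place the two large Pyr groups on the convex face (trans to the carbonyls), which is also the geometry-retentive outcome for the E,E-diene, so E/Z leakage in the triplet is stereoconvergent; closest known reaction type: Ir- or thioxanthone-sensitised intramolecular [2+2] of tethered cinnamates and 1,8-naphthalenediol-templated cinnamate photodimerisation to β-truxinates.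

**Step 6**
Reactants: 11 meso anhydride (1R,5S,6R,7S)-6,7-bis(4-methoxy-3-methyl-2-oxo-2H-pyran-6-yl)-6,7-dimethyl-3-oxabicyclo[3.2.0]heptane-2,4-dione
Product: 12 (1S,2R,3S,4R)-2-(methoxycarbonyl)-3,4-bis(4-methoxy-3-methyl-2-oxo-2H-pyran-6-yl)-3,4-dimethylcyclobutane-1-carboxylic acid (target)
Conditions: quinidine (1.1 equiv, recovered), MeOH (3 equiv), toluene/CCl4 1:1, −55 °C, 60–96 h; 2 M HCl wash
Reagents that add atoms: methanol, CO
Why: Cinchona-alkaloid-mediated desymmetrising methanolysis of a meso cyclic anhydride (Bolm-type): the quinidine–methanol complex delivers methanol to only one of the two enantiotopic carbonyls (the one on the R-configured ring-fusion carbon C1 of 11), so the new ester C–O bond fixes the absolute configuration of all four centres, whose relative configuration was set in step 5; the pyranones and the α-CH centres are untouched at −55 °C.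

**Compound list**
1 | ethyl 2-methyl-3-oxobutanoate (racemic) | CCOC(=O)C(C)C(C)=O | starting material
2 | ethyl (E)-3-methoxy-2-methylbut-2-enoate | CCOC(=O)/C(C)=C(\C)OC | intermediate
3 | ethyl (E)-3-methyl-4-oxobut-2-enoate | CCOC(=O)/C=C(\C)C=O | starting material
4 | lithium 1-ethoxy-3-methoxy-2-methylbuta-1,3-dien-1-olate (dienolate of 2) | C=C(OC)C(C)=C(OCC)O[Li] | intermediate (not isolated)
5 | lithium alkoxide of diethyl (2E,6E)-4-hydroxy-6-methoxy-3,7-dimethylocta-2,6-dienedioate (racemic aldolate) | CCOC(=O)/C=C(\C)C(O[Li])C/C(OC)=C(/C)C(=O)OCC | intermediate (not isolated)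
6 | ethyl (E)-3-(4-methoxy-5-methyl-6-oxo-3,6-dihydro-2H-pyran-2-yl)but-2-enoate (racemic) | CCOC(=O)/C=C(\C)C1CC(OC)=C(C)C(=O)O1 | intermediate
7 | ethyl (E)-3-(4-methoxy-3-methyl-2-oxo-2H-pyran-6-yl)but-2-enoate | CCOC(=O)/C=C(\C)c1cc(OC)c(C)c(=O)o1 | intermediate
8 | trimethylstannyl (E)-3-(4-methoxy-3-methyl-2-oxo-2H-pyran-6-yl)but-2-enoate | C[Sn](C)(C)OC(=O)/C=C(\C)c1cc(OC)c(C)c(=O)o1 | intermediate (not isolated)
9 | (E)-3-(4-methoxy-3-methyl-2-oxo-2H-pyran-6-yl)but-2-enoic acid | OC(=O)/C=C(\C)c1cc(OC)c(C)c(=O)o1 | intermediate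
10 | (2E,2′E)-3-(4-methoxy-3-methyl-2-oxo-2H-pyran-6-yl)but-2-enoic anhydride | O=C(/C=C(\C)c1cc(OC)c(C)c(=O)o1)OC(=O)/C=C(\C)c1cc(OC)c(C)c(=O)o1 | intermediate (not isolated)
11 | (1R,5S,6R,7S)-6,7-bis(4-methoxy-3-methyl-2-oxo-2H-pyran-6-yl)-6,7-dimethyl-3-oxabicyclo[3.2.0]heptane-2,4-dione (meso) | O1C(=O)[C@@H]2[C@H](C1=O)[C@@](C)(c3cc(OC)c(C)c(=O)o3)[C@@]2(C)c4cc(OC)c(C)c(=O)o4 | intermediate
12 | (1S,2R,3S,4R)-2-(methoxycarbonyl)-3,4-bis(4-methoxy-3-methyl-2-oxo-2H-pyran-6-yl)-3,4-dimethylcyclobutane-1-carboxylic acid | COC(=O)[C@@H]1[C@H](C(=O)O)[C@@](C)(c2cc(OC)c(C)c(=O)o2)[C@@]1(C)c1cc(OC)c(C)c(=O)o1 | target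

**Totals**
Total step count: 6. Longest linear sequence: 6 steps (1 → 2 → 6 → 7 → 9 → 11 → 12).

**Steps most likely to fail**

Step 5 (the proposed photocycloaddition). The diradical may close to a mixture of diastereomers at the quaternary carbons, disproportionate by hydrogen transfer, or the anhydride may hydrolyse. The fallback is the known covalent-template photodimerisation. It sets out from 9: two molecules of 9 are esterified with naphthalene-1,8-diol (DCC, DMAP, CH2Cl2) to naphthalene-1,8-diyl bis[(E)-3-(Pyr)but-2-enoate] F1. Irradiation at 365 nm, where the peri-held arms stack head-to-head and add with retention as established for cinnamates, gives the cyclic diester naphthalene-1,8-diyl (1R,2S,3R,4S)-3,4-dimethyl-3,4-bis(Pyr)cyclobutane-1,2-dicarboxylate F2. LiOH in THF/H2O at 0 °C then frees the meso diacid (1R,2S,3R,4S)-3,4-dimethyl-3,4-bis(Pyr)cyclobutane-1,2-dicarboxylic acid F3, and Ac2O at 60 °C closes it to the anhydride, coming back to the route at 11.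

Step 6 (desymmetrisation). The anhydride is flanked by two quaternary carbons and is polar, so rate, solubility at −55 °C and ee may all suffer, and the sense of induction is an extrapolation. The fallback replaces asymmetric induction by resolution. It sets out from 11: uncatalysed opening (MeOH, DMAP cat., CH2Cl2, rt) gives the racemic hemiester, a 1:1 mixture of the target and its enantiomer (1R,2S,3R,4S)-2-(methoxycarbonyl)-3,4-bis(Pyr)-3,4-dimethylcyclobutane-1-carboxylic acid F4. Preparative chiral SFC separates them, coming back to the route at 12.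

Step 3 (DDQ dehydrogenation). The C6–H of 6 is allylic to an electron-poor enoate, not to a styrene as in the kavalactone precedents, and may react sluggishly. The fallback builds the pyranone at the right oxidation level by known dianion chemistry. It sets out from 1 and 3: the dianion of 1 (NaH, then n-BuLi, THF) adds to aldehyde 3 to give diethyl (E)-4-hydroxy-3,7-dimethyl-6-oxooct-2-enedioate F5. Dess–Martin oxidation gives diethyl (E)-3,7-dimethyl-4,6-dioxooct-2-enedioate F6, and DBU in toluene cyclises it to ethyl (E)-3-(4-hydroxy-3-methyl-2-oxo-2H-pyran-6-yl)but-2-enoate F7. O-Methylation (Me2SO4, K2CO3, acetone) comes back to the route at 7.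

**Further compounds**
F1 | step 5 | naphthalene-1,8-diyl bis[(E)-3-(4-methoxy-3-methyl-2-oxo-2H-pyran-6-yl)but-2-enoate] | O=C(/C=C(\C)c1cc(OC)c(C)c(=O)o1)Oc1cccc2cccc(OC(=O)/C=C(\C)c3cc(OC)c(C)c(=O)o3)c12
F2 | step 5 | naphthalene-1,8-diyl (1R,2S,3R,4S)-3,4-bis(4-methoxy-3-methyl-2-oxo-2H-pyran-6-yl)-3,4-dimethylcyclobutane-1,2-dicarboxylate (cyclic diester) | O5C(=O)[C@@H]1[C@H](C(=O)Oc2cccc3cccc5c23)[C@@](C)(c6cc(OC)c(C)c(=O)o6)[C@@]1(C)c7cc(OC)c(C)c(=O)o7
F3 | step 5 | (1R,2S,3R,4S)-3,4-bis(4-methoxy-3-methyl-2-oxo-2H-pyran-6-yl)-3,4-dimethylcyclobutane-1,2-dicarboxylic acid (meso) | OC(=O)[C@@H]1[C@H](C(=O)O)[C@@](C)(c2cc(OC)c(C)c(=O)o2)[C@@]1(C)c1cc(OC)c(C)c(=O)o1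
F4 | step 6 | (1R,2S,3R,4S)-2-(methoxycarbonyl)-3,4-bis(4-methoxy-3-methyl-2-oxo-2H-pyran-6-yl)-3,4-dimethylcyclobutane-1-carboxylic acid (enantiomer of 12) | COC(=O)[C@H]1[C@@H](C(=O)O)[C@](C)(c2cc(OC)c(C)c(=O)o2)[C@]1(C)c1cc(OC)c(C)c(=O)o1
F5 | step 3 | diethyl (E)-4-hydroxy-3,7-dimethyl-6-oxooct-2-enedioate | CCOC(=O)/C=C(\C)C(O)CC(=O)C(C)C(=O)OCC
F6 | step 3 | diethyl (E)-3,7-dimethyl-4,6-dioxooct-2-enedioate | CCOC(=O)/C=C(\C)C(=O)CC(=O)C(C)C(=O)OCC
F7 | step 3 | ethyl (E)-3-(4-hydroxy-3-methyl-2-oxo-2H-pyran-6-yl)but-2-enoate | CCOC(=O)/C=C(\C)c1cc(O)c(C)c(=O)o1
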